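**Target:** 4-{[(2R)-5-[(3R)-5,8-dihydroxy-1-oxoisochroman-3-yl]pentan-2-yl]oxy}-4-oxobutanoic acid (compound 16). Ring atoms are numbered C1 (carbonyl), O2, C3, C4, C4a, C5–C8, C8a; the side chain on C3 is C1'–C5', with C4' the carbinol carbon.

## Analysis of the target

Compound 16 is a 3,4-dihydroisocoumarin: benzene ring A is fused through C4a and C8a to the δ-lactone ring B (C1, O2, C3, C4). Ring A carries a para pair of phenols at C5 and C8, so the aromatic part is a gentisic acid unit. C3 bears a pentyl chain whose C4' oxygen is esterified by succinic acid, with the far carboxyl group free. There are two stereocentres, C3 (R) and C4' (R), in a 1,5-relationship across three methylene groups; neither can control the other, so each needs its own source of chirality. The sensitive groups are the hydroquinone (air oxidation), the lactone and the secondary succinate ester (both open to base and hard to tell apart), and the free acid. The real difficulty is selectivity: the two secondary oxygens (O2 and the C4' oxygen) must end in different acyl groups, and the carboxyl carbon C1 must sit on the most crowded ring position, between the side chain and an oxygen substituent. The strategy rests on one feature of the ring-opened form. C8a is the only hydrogen-bearing position ortho to C4a (C5 carries oxygen), and the C3 oxygen is two carbons (C3, C4) from the ring. A metal bound to that oxygen therefore reaches C8a through a six-membered metallacycle, and C1 can be inserted last as carbon monoxide between C8a and O2.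

## Retrosynthetic reasoning

**16 to 14 (through 15).** The two phenolic hydroxyls are traced back to methyl ethers. The hydroquinone is the most fragile part of 16 and would interfere with acylation and with any metal-mediated step, so it is unveiled last. In the forward direction the para-dimethoxyarene of 14 is oxidised to quinone 15, which is reduced at once. Electron-transfer oxidation and mild reduction leave the lactone, the succinate ester and the acid alone, where hydrolytic or strongly Lewis acidic ether cleavage would endanger them.

**14 to 12 and 13.** The ester C–O bond between the C4' oxygen and the succinyl carbonyl is cut. Opening of anhydride 13 by alcohol 12 gives the half ester with the acid already free, so no protecting group is needed on the carboxyl. This comes after ring closure because a free acid would compete as a directing group in the metal-mediated step.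

**12 to 11.** The C4' oxygen is carried as a benzyl ether. It keeps the two secondary oxygens distinct from the chiral pool onwards and tolerates organomagnesium and oxidative palladium conditions. Hydrogenolysis removes it without touching ring B, because the C3–O2 bond is homobenzylic and not benzylic.

**11 to 9 and 10 (key disconnection).** Both bonds at C1 are cut, C8a–C1 and C1–O2. Cutting C3–O2 or C3–C4 instead would force C3 to be created during ring formation. Removing C1 as 10 leaves alcohol 9, an arene with a plain C8a–H bond and a hydroxyalkyl chain, so no halogen or carboxyl has to be placed beforehand on the hindered ring position. Both stereocentres are already in 9 and neither new bond touches them. In the forward direction the C3 alkoxide must deliver divalent palladium to C8a–H, 10 must insert, and C–O reductive elimination must outrun oxidation of the carbinol.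

**9 to 3 and 8.** The chain of 9 is cut between C3 and C4 of the heptane (C1'–C2' of the target side chain). This lies midway between the stereocentres, so each fragment carries exactly one and the coupling touches neither. Epoxide 3 is the electrophile at its unsubstituted carbon and organomagnesium 8 the nucleophile, which leaves the C–O bond at the stereocentre intact. Reagent 8 comes from bromide 7.

**3 to 2 to 1.** The C3 stereocentre is traced to the epoxide oxygen added to the allyl double bond of 1. Racemic 2 is resolved by hydrolytic kinetic resolution; this gives up half of a cheap one-step intermediate in return for dependable enantiopurity of a monosubstituted oxirane.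

**7 to 6 to 5 to 4.** The C4' stereocentre is taken from diol 4. Its two hydroxyls are told apart by closing the cyclic benzylidene acetal 5 and opening it reductively, which puts the benzyl group on the secondary oxygen and frees the primary alcohol in 6. Alcohol 6 is converted into 7. No step acts at the stereocentre.

## Alternatives that were turned down

**Alternative 1:** C3–C4 and the C1–O2 acyl bond are cut, leading to 5,8-dimethoxyisochromane-1,3-dione A1 and the aldehyde tert-butyl [(2R)-6-oxohexan-2-yl] butanedioate A2.
- **Key step:** a bifunctional cinchona squaramide would direct the enol of A1 onto one face of A2. The resulting alkoxide would open the anhydride at the aryl carbonyl, giving (3R,4S)-3-[(R)-4-[(4-tert-butoxy-4-oxobutanoyl)oxy]pentyl]-5,8-dimethoxy-1-oxoisochromane-4-carboxylic acid A3. The C4 carboxyl is then removed.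
- **For:** C3 and ring B arise in one catalytic step, the substitution of ring A is fixed by A1, and the succinate is already in place. It is stronger than the chosen route on two points: C3 is made by catalysis and not by a resolution, and no hindered aryl C–H bond has to be activated.
- **Against:**
  - A1 needs a carbon homologation of a benzoic acid and several steps.
  - A2 is an enolisable aliphatic aldehyde, the less favourable class for this annulation (self-condensation, weaker facial control).
  - The C8 methoxy group flanks the carbonyl that must be acylated.
  - A3 carries a carbon that 16 lacks. Its removal needs forcing conditions, under which the C4 carbanion can expel the C3 oxygen (ring opening, loss of C3 integrity).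
  - The tert-butyl ester adds an acid step at the end.
- **Comparison:** the chosen route is shorter, introduces no carbon that must be removed, and takes both stereocentres from sources of predictable purity.

**Alternative 2:** C3–O2 is cut with C1 at the alcohol oxidation level, leading to [2-(but-3-en-1-yl)-3,6-dimethoxyphenyl]methanol A4.
- **Key step:** divalent palladium with a chiral aryl sulfoxide–oxazoline ligand would cleave the allylic C3–H bond. The benzylic hydroxyl would attack the internal end of the π-allyl, giving (S)-5,8-dimethoxy-3-vinylisochromane A5. The S descriptor comes from the rank of the vinyl group; the spatial arrangement is that of C3 in 16.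
- **For:** A4 is quickly made, C3 is set by the catalyst without a resolution, and an allylic C–H bond is easier to cleave than the flanked aryl C–H bond of 9. On that last point it is stronger.
- **Against:**
  - A5 is far from 16. The chain must be grown by cross-metathesis with tert-butyldimethyl{[(2R)-pent-4-en-2-yl]oxy}silane A6 and then hydrogenated, while the C3–O2 bond is allylic and open to hydrogenolysis.
  - C1 must be raised from ether to lactone level next to an electron-rich arene.
  - Any shortfall in enantioselectivity becomes a 1,5-diastereomer mixture that is hard to separate.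
  - The electron-rich benzylic alcohol of A4 may be oxidised under the oxidative conditions.
- **Comparison:** the chosen route closes ring B at the final oxidation level with the complete chain attached, and saves about four steps after the key step.

**Alternative 3:** ring A is dismantled at C6–C7 and C4a–C8a, leading to 1-methoxy-1,3-bis(trimethylsilyloxy)buta-1,3-diene A7 and the keto acetal benzyl [(2R,6R)-9-(benzyloxy)-6-[(tert-butyldimethylsilyl)oxy]-10,10-dimethoxy-8-oxodecan-2-yl] butanedioate A8.
- **Key step:** under a strong Lewis acid the terminal carbon of A7 would bond to the acetal carbon and its central carbon to the ketone carbon. Loss of two alcohol molecules and one of water would aromatise to methyl 3-(benzyloxy)-6-hydroxy-2-[(2R,6R)-6-[(4-benzyloxy-4-oxobutanoyl)oxy]-2-(tert-butyldimethylsilyloxy)heptyl]benzoate A9.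
- **For:** the positions of all four substituents on ring A follow from the condensation, so no site selectivity on an arene is needed. The phenol oxygens come out differentiated and are released by hydrogenolysis, a milder end than the cerium oxidation of the chosen route. On both points it is stronger.
- **Against:**
  - It builds a benzene ring that can be bought with the right oxygen pattern.
  - A8 carries both stereocentres, a β-silyloxy ketone, an α-alkoxy group, an acetal and two esters. Making it would take more steps than the whole chosen route.
  - The β-silyloxy ketone is prone to elimination under the Lewis acid.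
  - Desilylation and lactonisation still follow the key step.
- **Comparison:** the chosen route uses ring A as purchased and adds a single carbon to it.

Key step: step 7

## Route

Remark on the chemistry: the (S,S)-configured cobalt salen catalyst is taken to hydrolyse the (R)-enantiomer of 2 and leave the (S)-epoxide, as with other monosubstituted alkyl oxiranes; if the sense were the reverse, the (R,R)-catalyst would be used.

Step 1
Reactants: 1 2-allyl-1,4-dimethoxybenzene
Product: 2 rac-2-[(2,5-dimethoxyphenyl)methyl]oxirane
Conditions: mCPBA, NaHCO3, CH2Cl2, 0 °C to rt
Reagents that add atoms: mCPBA (3-chloroperoxybenzoic acid), O=C(OO)c1cccc(Cl)c1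
Why: Prilezhaev epoxidation of the isolated terminal alkene; the buffered peracid should leave the dimethoxyarene untouched, and a racemate is intended because the next step resolves it.

Step 2
Reactants: 2 rac-2-[(2,5-dimethoxyphenyl)methyl]oxirane
Product: 3 (S)-2-[(2,5-dimethoxyphenyl)methyl]oxirane
Conditions: (S,S)-(salen)Co(OAc) (0.5 mol%; salen = N,N'-bis(3,5-di-tert-butylsalicylidene)cyclohexane-1,2-diaminate), H2O (0.55 equiv), THF, 0 °C to rt
Reagents that add atoms: none
Why: Hydrolytic kinetic resolution: the chiral trivalent cobalt complex hydrolyses the (R)-epoxide to the diol and leaves the (S)-epoxide, which is separated from the polar diol. This sets the configuration that becomes C3 of the target; running slightly past half conversion should secure high enantiopurity.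

Step 3
Reactants: 4 (R)-butane-1,3-diol
Product: 5 (2S,4R)-4-methyl-2-phenyl-1,3-dioxane
Conditions: PhCH(OMe)2, camphorsulfonic acid (cat.), CH2Cl2, rt
Reagents that add atoms: benzaldehyde dimethyl acetal, COC(OC)c1ccccc1
Why: Acid-catalysed transacetalisation under thermodynamic control, which places phenyl and methyl both equatorial; the acetal carbon is a temporary stereocentre that is lost in step 4, and the pool stereocentre is not involved.

Step 4
Reactants: 5 (2S,4R)-4-methyl-2-phenyl-1,3-dioxane
Product: 6 (R)-3-(benzyloxy)butan-1-ol
Conditions: i-Bu2AlH, CH2Cl2, 0 °C to rt; aq. potassium sodium tartrate work-up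
Reagents that add atoms: none
Why: Regioselective reductive opening of a benzylidene acetal: aluminium binds the less hindered oxygen (on the CH2), that C–O bond ionises, and hydride reduces the oxocarbenium ion. The benzyl group therefore stays on the secondary oxygen and the primary alcohol is freed.

Step 5
Reactants: 6 (R)-3-(benzyloxy)butan-1-ol
Product: 7 (R)-{[(4-bromobutan-2-yl)oxy]methyl}benzene
Conditions: CBr4, PPh3, CH2Cl2, 0 °C
Reagents that add atoms: carbon tetrabromide, BrC(Br)(Br)Br
Why: Appel reaction of a primary alcohol under neutral conditions; the substitution occurs two carbons from the stereocentre, which stays untouched.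

Step 6
Reactants: 7 (R)-{[(4-bromobutan-2-yl)oxy]methyl}benzene; 3 (S)-2-[(2,5-dimethoxyphenyl)methyl]oxirane
Product: 9 (2R,6R)-6-(benzyloxy)-1-(2,5-dimethoxyphenyl)heptan-2-ol, via alkylmagnesium bromide 8 (not isolated)
Conditions: Mg, BrCH2CH2Br (cat.), THF, rt to 40 °C; then CuI (10 mol%), 3, THF, −30 to 0 °C
Reagents that add atoms: none
Why: Grignard formation (a γ-alkoxy organomagnesium has no β-leaving group and should be stable), then copper-catalysed SN2 opening of the monosubstituted epoxide at its CH2 terminus. The C–O bond at the epoxide stereocentre is not broken, so its geometry is retained; the descriptor changes from S to R only because the ranks of the two carbon substituents swap.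

Step 7
Reactants: 9 (2R,6R)-6-(benzyloxy)-1-(2,5-dimethoxyphenyl)heptan-2-ol; 10 carbon monoxide
Product: 11 (R)-3-[(R)-4-(benzyloxy)pentyl]-5,8-dimethoxyisochroman-1-one
Conditions: Pd(OAc)2 (10 mol%), N-(menthyloxycarbonyl)-L-leucine (20 mol%), AgOAc (3 equiv), Li2CO3 (1 equiv), CO (1 atm), ClCH2CH2Cl, 110 °C
Reagents that add atoms: none
Why: Hydroxyl-directed C–H carbonylation, a known reaction of phenethyl alcohols that gives isochroman-1-ones; the secondary alcohol 9 belongs to the less reactive part of that substrate class. The alkoxide of 9 binds divalent palladium, and a carboxylate-assisted concerted metalation–deprotonation cleaves the C8a–H bond to give a six-membered palladacycle (Pd, O2, C3, C4, C4a, C8a). CO 10 inserts into the aryl–palladium bond to give a seven-membered acyl palladium alkoxide, and C–O reductive elimination releases the lactone; seen from the acyl carbon this is a 6-exo-trig closure of ring B that forms C8a–C1 and C1–O2. Two equivalents of AgOAc return zerovalent palladium to the divalent state. No stereocentre is formed, and the C3–O bond and C4' are not involved, so both configurations should carry through. Site selectivity is secured by the substrate: of the two positions ortho to the side chain one bears a methoxy group, so only C8a can close a palladacycle; C6 and C7 are out of reach of the tether, and the benzyl ether oxygen is a far weaker donor than the alkoxide. Chemoselectivity against β-hydride elimination of the palladium alkoxide (ketone formation) rests on the amino acid ligand accelerating C–H cleavage and on CO occupying the site that β-hydride elimination needs.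

Step 8
Reactants: 11 (R)-3-[(R)-4-(benzyloxy)pentyl]-5,8-dimethoxyisochroman-1-one
Product: 12 (R)-3-[(R)-4-hydroxypentyl]-5,8-dimethoxyisochroman-1-one
Conditions: H2 (1 atm), Pd/C (10 wt%), EtOAc, rt
Reagents that add atoms: none
Why: Hydrogenolysis of the benzyl ether; the lactone C3–O2 bond is homobenzylic and the aryl methyl ethers are inert, so only the benzyl group should be lost.

Step 9
Reactants: 12 (R)-3-[(R)-4-hydroxypentyl]-5,8-dimethoxyisochroman-1-one; 13 succinic anhydride
Product: 14 4-{[(2R)-5-[(3R)-5,8-dimethoxy-1-oxoisochroman-3-yl]pentan-2-yl]oxy}-4-oxobutanoic acid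
Conditions: succinic anhydride, DMAP (cat.), Et3N, CH2Cl2, rt; dilute acid work-up
Reagents that add atoms: none
Why: DMAP-catalysed ring opening of a cyclic anhydride by the secondary alcohol gives the half ester directly, with retention at C4' because only the O–H bond reacts; the lactone is stable to these mild basic conditions.

Step 10
Reactants: 14 4-{[(2R)-5-[(3R)-5,8-dimethoxy-1-oxoisochroman-3-yl]pentan-2-yl]oxy}-4-oxobutanoic acid
Product: 16 4-{[(2R)-5-[(3R)-5,8-dihydroxy-1-oxoisochroman-3-yl]pentan-2-yl]oxy}-4-oxobutanoic acid, via quinone 15 (not isolated)
Conditions: (NH4)2Ce(NO3)6 (2.5 equiv), MeCN/H2O, 0 °C; then Na2S2O4, EtOAc/H2O, rt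
Reagents that add atoms: water, O
Why: Oxidative demethylation of a para-dimethoxyarene by tetravalent cerium (arene radical cation, attack of water, loss of methanol) gives acyl quinone 15, which is kept in solution and reduced at once by dithionite to the hydroquinone. Esters, lactone, acid and both stereocentres are not affected by either reagent.

## Compound list

1 | 2-allyl-1,4-dimethoxybenzene | C=CCc1cc(OC)ccc1OC | starting material
2 | rac-2-[(2,5-dimethoxyphenyl)methyl]oxirane | COc1ccc(OC)c(CC2CO2)c1 | intermediate
3 | (S)-2-[(2,5-dimethoxyphenyl)methyl]oxirane | COc1ccc(OC)c(C[C@H]2CO2)c1 | intermediate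
4 | (R)-butane-1,3-diol | C[C@@H](O)CCO | starting material
5 | (2S,4R)-4-methyl-2-phenyl-1,3-dioxane | C[C@@H]1CCO[C@H](c2ccccc2)O1 | intermediate
6 | (R)-3-(benzyloxy)butan-1-ol | C[C@@H](OCc1ccccc1)CCO | intermediate
7 | (R)-{[(4-bromobutan-2-yl)oxy]methyl}benzene | C[C@@H](OCc1ccccc1)CCBr | intermediate
8 | (R)-[3-(benzyloxy)butyl]magnesium bromide | C[C@@H](OCc1ccccc1)CC[Mg]Br | intermediate
9 | (2R,6R)-6-(benzyloxy)-1-(2,5-dimethoxyphenyl)heptan-2-ol | COc1ccc(OC)c(C[C@H](O)CCC[C@@H](C)OCc2ccccc2)c1 | intermediate
10 | carbon monoxide | [C-]#[O+] | starting material
11 | (R)-3-[(R)-4-(benzyloxy)pentyl]-5,8-dimethoxyisochroman-1-one | C[C@H](CCC[C@@H]1Cc2c(OC)ccc(OC)c2C(=O)O1)OCc1ccccc1 | intermediate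
12 | (R)-3-[(R)-4-hydroxypentyl]-5,8-dimethoxyisochroman-1-one | C[C@H](CCC[C@@H]1Cc2c(OC)ccc(OC)c2C(=O)O1)O | intermediate
13 | succinic anhydride | O=C1CCC(=O)O1 | starting material
14 | 4-{[(2R)-5-[(3R)-5,8-dimethoxy-1-oxoisochroman-3-yl]pentan-2-yl]oxy}-4-oxobutanoic acid | C[C@H](CCC[C@@H]1Cc2c(OC)ccc(OC)c2C(=O)O1)OC(=O)CCC(=O)O | intermediate
15 | 4-oxo-4-{[(2R)-5-[(3R)-1,5,8-trioxo-3,4,5,8-tetrahydro-1H-isochromen-3-yl]pentan-2-yl]oxy}butanoic acid | C[C@H](CCC[C@@H]1CC2=C(C(=O)C=CC2=O)C(=O)O1)OC(=O)CCC(=O)O | intermediate
16 | 4-{[(2R)-5-[(3R)-5,8-dihydroxy-1-oxoisochroman-3-yl]pentan-2-yl]oxy}-4-oxobutanoic acid | C[C@H](CCC[C@@H]1Cc2c(O)ccc(O)c2C(=O)O1)OC(=O)CCC(=O)O | target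

## Step count and least certain steps

Total step count: 10. Longest linear sequence: 8 steps (steps 3 to 10, from 4 to 16); the branch from 1 joins at step 6 after 2 steps.

**Step 7 (key step).** The palladium alkoxide of the secondary alcohol may undergo β-hydride elimination faster than C–H cleavage, which oxidises the carbinol and erases C3. Metalation at C8a may also be slow, because that C–H bond is flanked by the side chain and a methoxy group. Oxidative alkoxycarbonylation of the hydroxyl without C–H cleavage is a further drain. The fallback sets out from 9 and returns at 11 by electrophilic aromatic substitution, without a metal on the carbinol oxygen. Alcohol 9 is converted with chloromethyl methyl ether and i-Pr2NEt into 2-[(2R,6R)-6-(benzyloxy)-2-(methoxymethoxy)heptyl]-1,4-dimethoxybenzene F1. Me3SiOTf in CH2Cl2 at 0 °C ionises the acetal, and the oxocarbenium ion closes onto C8a in an oxa-Pictet–Spengler cyclisation to give (R)-3-[(R)-4-(benzyloxy)pentyl]-5,8-dimethoxyisochromane F2; C8a is the only free ortho position and is activated by the neighbouring methoxy group. Hydride abstraction from C1 with DDQ in wet CH2Cl2 should give (3R)-3-[(R)-4-(benzyloxy)pentyl]-5,8-dimethoxyisochroman-1-ol F3, since C1 is both benzylic and α to oxygen and should react ahead of the benzyl ether. Oxidation of the lactol with PhI(OAc)2 and catalytic TEMPO returns 11. This costs three more steps.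

**Step 6.** Formation of 8 may be accompanied by Wurtz-type homocoupling. In the coupling, Lewis acidic magnesium halide may open 3 to a bromohydrin or isomerise it (Meinwald rearrangement) before alkyl transfer from copper occurs. The fallback sets out from 7 and returns at 9 with a sulfone-stabilised carbanion as the nucleophile. Bromide 7 and PhSO2Na in DMF give (R)-{[(4-(phenylsulfonyl)butan-2-yl)oxy]methyl}benzene F4. Deprotonation with n-BuLi in THF at −78 °C and addition of 3 with BF3·OEt2 give (2S,6R)-6-(benzyloxy)-1-(2,5-dimethoxyphenyl)-4-(phenylsulfonyl)heptan-2-ol F5 as both C4 epimers; the C2 descriptor changes by ranking only. Reductive desulfonylation with Na/Hg and Na2HPO4 in MeOH returns 9.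

**Step 10.** The arene of 14 is deactivated by the lactone carbonyl, so electron transfer to tetravalent cerium may be slow. Over-oxidation, and addition of water or nitrate to the very electrophilic acyl quinone, may then compete. The fallback sets out from 14 and returns at 15 by splitting the task into a chelation-controlled ether cleavage and a much easier oxidation. BCl3 in CH2Cl2 at −78 to 0 °C should cleave only the C8 methyl ether, which lies peri to the lactone carbonyl and binds boron, giving 4-{[(2R)-5-[(3R)-8-hydroxy-5-methoxy-1-oxoisochroman-3-yl]pentan-2-yl]oxy}-4-oxobutanoic acid F6. This para-methoxyphenol is oxidised by PhI(OAc)2 in aqueous MeCN to 15, which is reduced with Na2S2O4 as in step 10.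

**Step 4.** Cleavage of the acetal may be incompletely regioselective, giving some of the primary benzyl ether, which is hard to separate from 6. The fallback sets out from 4 and returns at 6 by a protecting-group sequence. Diol 4 with t-BuPh2SiCl and imidazole gives (R)-4-[(tert-butyldiphenylsilyl)oxy]butan-2-ol F7 by selective silylation of the primary hydroxyl. NaH and benzyl bromide in THF give (R)-[3-(benzyloxy)butoxy](tert-butyl)diphenylsilane F8. Bu4NF in THF returns 6.

## Further compounds

F1 | step 7 | 2-[(2R,6R)-6-(benzyloxy)-2-(methoxymethoxy)heptyl]-1,4-dimethoxybenzene | COc1ccc(OC)c(C[C@H](OCOC)CCC[C@@H](C)OCc2ccccc2)c1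
F2 | step 7 | (R)-3-[(R)-4-(benzyloxy)pentyl]-5,8-dimethoxyisochromane | C[C@H](CCC[C@@H]1Cc2c(OC)ccc(OC)c2CO1)OCc1ccccc1
F3 | step 7 | (3R)-3-[(R)-4-(benzyloxy)pentyl]-5,8-dimethoxyisochroman-1-ol (both C1 epimers) | C[C@H](CCC[C@@H]1Cc2c(OC)ccc(OC)c2C(O)O1)OCc1ccccc1
F4 | step 6 | (R)-{[(4-(phenylsulfonyl)butan-2-yl)oxy]methyl}benzene | C[C@@H](OCc1ccccc1)CCS(=O)(=O)c1ccccc1
F5 | step 6 | (2S,6R)-6-(benzyloxy)-1-(2,5-dimethoxyphenyl)-4-(phenylsulfonyl)heptan-2-ol (both C4 epimers) | COc1ccc(OC)c(C[C@H](O)CC(C[C@@H](C)OCc2ccccc2)S(=O)(=O)c2ccccc2)c1
F6 | step 10 | 4-{[(2R)-5-[(3R)-8-hydroxy-5-methoxy-1-oxoisochroman-3-yl]pentan-2-yl]oxy}-4-oxobutanoic acid | C[C@H](CCC[C@@H]1Cc2c(OC)ccc(O)c2C(=O)O1)OC(=O)CCC(=O)O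
F7 | step 4 | (R)-4-[(tert-butyldiphenylsilyl)oxy]butan-2-ol | C[C@@H](O)CCO[Si](c1ccccc1)(c1ccccc1)C(C)(C)C
F8 | step 4 | (R)-[3-(benzyloxy)butoxy](tert-butyl)diphenylsilane | C[C@@H](OCc1ccccc1)CCO[Si](c1ccccc1)(c1ccccc1)C(C)(C)C
A1 | alternative 1 | 5,8-dimethoxyisochromane-1,3-dione | COc1ccc(OC)c2c1CC(=O)OC2=O
A2 | alternative 1 | tert-butyl [(2R)-6-oxohexan-2-yl] butanedioate | C[C@H](CCCC=O)OC(=O)CCC(=O)OC(C)(C)C
A3 | alternative 1 | (3R,4S)-3-[(R)-4-[(4-tert-butoxy-4-oxobutanoyl)oxy]pentyl]-5,8-dimethoxy-1-oxoisochromane-4-carboxylic acid | C[C@H](CCC[C@@H]1[C@@H](C(=O)O)c2c(OC)ccc(OC)c2C(=O)O1)OC(=O)CCC(=O)OC(C)(C)C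
A4 | alternative 2 | [2-(but-3-en-1-yl)-3,6-dimethoxyphenyl]methanol | C=CCCc1c(OC)ccc(OC)c1CO
A5 | alternative 2 | (S)-5,8-dimethoxy-3-vinylisochromane | C=C[C@@H]1Cc2c(OC)ccc(OC)c2CO1
A6 | alternative 2 | tert-butyldimethyl{[(2R)-pent-4-en-2-yl]oxy}silane | C=CC[C@@H](C)O[Si](C)(C)C(C)(C)C
A7 | alternative 3 | 1-methoxy-1,3-bis(trimethylsilyloxy)buta-1,3-diene | C=C(O[Si](C)(C)C)C=C(OC)O[Si](C)(C)C
A8 | alternative 3 | benzyl [(2R,6R)-9-(benzyloxy)-6-[(tert-butyldimethylsilyl)oxy]-10,10-dimethoxy-8-oxodecan-2-yl] butanedioate (C9 unspecified) | COC(OC)C(OCc1ccccc1)C(=O)C[C@H](O[Si](C)(C)C(C)(C)C)CCC[C@@H](C)OC(=O)CCC(=O)OCc1ccccc1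
A9 | alternative 3 | methyl 3-(benzyloxy)-6-hydroxy-2-[(2R,6R)-6-[(4-benzyloxy-4-oxobutanoyl)oxy]-2-(tert-butyldimethylsilyloxy)heptyl]benzoate | COC(=O)c1c(O)ccc(OCc2ccccc2)c1C[C@H](O[Si](C)(C)C(C)(C)C)CCC[C@@H](C)OC(=O)CCC(=O)OCc1ccccc1
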